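**Plan** (locants are those of iridal: C1 = CHO, C6 = ring CH, C7 = ring carbon of the exocyclic alkene, C8 and C9 = ring CH2, C10 = carbinol carbon, C11 = quaternary carbon)

- Retrosynthesis: first the C1 oxidation level, the O-silyl group and the C10–CH3 bond (methyl addition to a ring ketone); then the ring bond C7–C8, cut to an (E)-enol tosylate and a cyclopropanol; then C7–C2 (acylation of a propanoate enolate), one ring CH2 (carbenoid) and the C10 oxygen (Wacker oxidation of a vinyl group); last C6–C11 (Ireland–Claisen rearrangement of a geranylgeranyl ester).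
- Forward: the acyclic C6–C11 bond is made first and carries the whole polyene chain; the alkenyl tosylate and a temporary three-membered ring follow; the only ring of the target is then closed at C7–C8; C10, C1 and deprotection finish the route.
- Stereochemistry: C6 and C11 come from the chair Ireland–Claisen transition state ((E)-alkene of geranylgeraniol, Z(O)-boron enolate), with a chiral diazaborolidine for the absolute sense. The C2=C7 geometry comes from a chelation-free (E)-selective enol tosylation and is carried through with retention. C10 comes from equatorial methyl addition to the ring ketone, steered by the axial C6 side chain.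
- Enabling feature: in the cyclohexane ring, C8 lies two carbons from the carbinol carbon C10. The unit C8–C9–C10(O) can therefore be stored as a 1-oxycyclopropane (temporary C8–C10 bond) whose strain-driven opening makes C8 a nucleophile and C10 a ketone. The exocyclic tetrasubstituted C7=C2–C1(=O) unit makes C7 the enol carbon of a β-keto ester.

Key step: step 10

Assumption: the (S,S)-diazaborolidine of step 4 is taken to induce the (2S,3R) acid 8; should the sense be opposite, its (R,R)-enantiomer is used and nothing else changes.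

**Step 1**
Reactants: 1 pentane-1,5-diol
Product: 2 5-(tert-butyldiphenylsilyloxy)pentan-1-ol
Conditions: NaH (1.0 equiv), THF, 0 °C to rt; then t-BuPh2SiCl (1.0 equiv), rt
Reagents that add atoms: tert-butylchlorodiphenylsilane, CC(C)(C)[Si](Cl)(c1ccccc1)c1ccccc1
Why: One equivalent of NaH gives a sparingly soluble monoalkoxide of the symmetrical diol, so this O-silylation (monoprotection) should stop at the mono-ether.

**Step 2**
Reactants: 2 5-(tert-butyldiphenylsilyloxy)pentan-1-ol
Product: 4 5-(tert-butyldiphenylsilyloxy)pentanoic acid, via aldehyde 3 (not isolated)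
Conditions: TEMPO (0.2 equiv), PhI(OAc)2 (2.2 equiv), MeCN/H2O 1:1, rt
Reagents that add atoms: water, O
Why: The nitroxyl-catalysed oxidation with a hypervalent iodine co-oxidant takes the primary alcohol through aldehyde 3 and its hydrate to the acid and leaves the silyl ether alone.

**Step 3**
Reactants: 4 5-(tert-butyldiphenylsilyloxy)pentanoic acid; 5 (2E,6E,10E)-geranylgeraniol
Product: 6 (2E,6E,10E)-3,7,11,15-tetramethylhexadeca-2,6,10,14-tetraen-1-yl 5-(tert-butyldiphenylsilyloxy)pentanoate
Conditions: DCC (1.1 equiv), DMAP (0.1 equiv), CH2Cl2, 0 °C to rt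
Reagents that add atoms: none
Why: Steglich esterification joins acid and allylic alcohol under neutral conditions that leave the (E)-trisubstituted alkenes in place.

**Step 4**
Reactants: 6 geranylgeranyl 5-(tert-butyldiphenylsilyloxy)pentanoate
Product: 8 (2S,3R,6E,10E)-2-[3-(tert-butyldiphenylsilyloxy)propyl]-3-ethenyl-3,7,11,15-tetramethylhexadeca-6,10,14-trienoic acid, via boron ketene acetal 7 (not isolated)
Conditions: (4S,5S)-2-bromo-4,5-diphenyl-1,3-bis{[3,5-bis(trifluoromethyl)phenyl]sulfonyl}-1,3,2-diazaborolidine (1.3 equiv), i-Pr2NEt (1.5 equiv), CH2Cl2, −78 °C; then −20 to 4 °C, 2–3 d; aqueous work-up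
Reagents that add atoms: none
Why: This is an enantioselective Ireland–Claisen rearrangement in which soft enolization with the bromoborane and i-Pr2NEt in CH2Cl2 gives the Z(O)-boron ketene acetal 7; its chair transition state places the silyloxypropyl arm and the homofarnesyl arm of the (E)-alkene equatorial and the methyl group axial, so the C6–C11 bond forms with the relative configuration of iridal, while the C2-symmetric sulfonamide ligand on boron selects the enantiotopic face and thereby sets both C6 and the quaternary C11.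

**Step 5**
Reactants: 8 Claisen acid; 9 methyl propanoate
Product: 11 methyl (4S,5R,8E,12E)-4-[3-(tert-butyldiphenylsilyloxy)propyl]-5-ethenyl-2,5,9,13,17-pentamethyl-3-oxooctadeca-8,12,16-trienoate (C2 epimers), via acylimidazole 10 (not isolated)
Conditions: 1,1'-carbonyldiimidazole (1.2 equiv), THF, rt; then added to the lithium enolate of 9 (3 equiv, from 9 and LiN(i-Pr)2, THF, −78 °C), −78 to −30 °C; aq NH4Cl
Reagents that add atoms: none
Why: In this crossed Claisen condensation the ester enolate attacks the activated carboxyl carbon C7 of the acyl imidazole, and the product is stored at once as its doubly stabilized enolate, which keeps base away from the C6–H and prevents a second addition.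

**Step 6**
Reactants: 11 β-keto ester
Product: 12 methyl (2E,4S,5R,8E,12E)-4-[3-(tert-butyldiphenylsilyloxy)propyl]-5-ethenyl-2,5,9,13,17-pentamethyl-3-(tosyloxy)octadeca-2,8,12,16-tetraenoate
Conditions: TsCl (1.5 equiv), Me2N(CH2)6NMe2 (1.5 equiv), MeCN, 0 °C to rt
Reagents that add atoms: p-toluenesulfonyl chloride, Cc1ccc(cc1)S(Cl)(=O)=O
Why: In this stereocomplementary enol tosylation of an α-substituted β-keto ester, the absence of a chelating metal ion means O-sulfonylation occurs on the open, dipole-minimized enolate and should give the (E)-tosylate, with the leaving group trans to the ester and cis to the C2 methyl, which is the geometry the C7–C8 bond later needs.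

**Step 7**
Reactants: 12 (E)-enol tosylate
Product: 13 methyl (2E,4S,5S,8E,12E)-5-acetyl-4-[3-(tert-butyldiphenylsilyloxy)propyl]-2,5,9,13,17-pentamethyl-3-(tosyloxy)octadeca-2,8,12,16-tetraenoate
Conditions: PdCl2 (0.2 equiv), CuCl (1.0 equiv), O2 (1 atm), DMF/H2O 7:1, rt
Reagents that add atoms: water, O (source of the ketone oxygen; O2 is the terminal oxidant)
Why: In this Tsuji–Wacker oxidation the monosubstituted vinyl group is the only alkene that binds divalent palladium readily, so Markovnikov hydroxypalladation and β-hydride elimination should give the methyl ketone while the trisubstituted chain alkenes and the electron-poor tetrasubstituted enol tosylate stay untouched.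

**Step 8**
Reactants: 13 methyl ketone
Product: 14 methyl (2E,4S,5S,8E,12E)-4-[3-(tert-butyldiphenylsilyloxy)propyl]-2,5,9,13,17-pentamethyl-3-(tosyloxy)-5-[1-(trimethylsilyloxy)ethenyl]octadeca-2,8,12,16-tetraenoate
Conditions: Me3SiOTf (1.3 equiv), Et3N (2.0 equiv), CH2Cl2, −78 to 0 °C; used without chromatography
Reagents that add atoms: trimethylsilyl triflate, C[Si](C)(C)OS(=O)(=O)C(F)(F)F
Why: Soft enolization (silyl enol ether formation) can only occur toward the methyl group because C11 is quaternary, and it avoids exposing the β-tosyloxy enoate to a strong base.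

**Step 9**
Reactants: 14 silyl enol ether
Product: 15 methyl (2E,4S,5S,8E,12E)-4-[3-(tert-butyldiphenylsilyloxy)propyl]-2,5,9,13,17-pentamethyl-3-(tosyloxy)-5-[1-(trimethylsilyloxy)cyclopropyl]octadeca-2,8,12,16-tetraenoate
Conditions: Et2Zn (1.5 equiv), CH2I2 (1.5 equiv), CH2Cl2, −20 to 0 °C
Reagents that add atoms: diiodomethane, ICI
Why: In this Simmons–Smith cyclopropanation the electron-rich terminal silyl enol ether should take up the zinc carbenoid much faster than the unactivated trisubstituted alkenes and the electron-poor enoate, which installs the missing ring methylene inside a temporary siloxycyclopropane whose two CH2 groups are equivalent and serve equally as C8 and C9.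

**Step 10**
Reactants: 15 siloxycyclopropane
Product: 17 methyl (2Z)-2-[(2R,3S)-2-[3-(tert-butyldiphenylsilyloxy)propyl]-3-methyl-4-oxo-3-[(3E,7E)-4,8,12-trimethyltrideca-3,7,11-trien-1-yl]cyclohexylidene]propanoate, via cyclopropanol 16 (not isolated)
Conditions: Pd(OAc)2 (0.10 equiv), XPhos (0.20 equiv), CsF (3.0 equiv), 1,4-dioxane (degassed), 80 °C
Reagents that add atoms: none
Why: Fluoride frees cyclopropanol 16 as its cesium alkoxide, zerovalent palladium inserts into the alkenyl C7–OTs bond with retention, the alkoxide displaces tosylate on divalent palladium, and strain-driven β-carbon elimination of either cyclopropane CH2 unmasks the C10 ketone and a primary C8–Pd bond (a palladium homoenolate) that reductively eliminates with C7. The closest known reaction type is the palladium-catalysed ring-opening cross-coupling of cyclopropanols and siloxycyclopropanes with aryl and alkenyl halides or sulfonates, here run intramolecularly. The cyclohexane ring closes by C(sp3)–C(sp2) reductive elimination from a seven-membered palladacycle, formally a 6-exo closure at C7 that leaves the C7=C2 double bond exocyclic. No stereocentre is created: the (2Z) geometry of the tetrasubstituted alkene is inherited from the (E)-enol tosylate because oxidative addition and reductive elimination both proceed with retention, and C6 and C11 are not touched. The step needs reductive elimination to outrun β-hydride elimination from C8–Pd and needs chemoselectivity against the three trisubstituted alkenes; the bulky biaryl phosphine, the carbonyl-chelated homoenolate and the favourable ring size should secure the former, and the inertness of unactivated trisubstituted alkenes toward alkyl- and alkenylpalladium species the latter.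

**Step 11**
Reactants: 17 cyclohexanone
Product: 18 methyl (2Z)-2-[(2R,3S,4S)-2-[3-(tert-butyldiphenylsilyloxy)propyl]-4-hydroxy-3,4-dimethyl-3-[(3E,7E)-4,8,12-trimethyltrideca-3,7,11-trien-1-yl]cyclohexylidene]propanoate
Conditions: MeLi (3 equiv), CeCl3 (anhydrous, 3.3 equiv), THF, −78 °C
Reagents that add atoms: methyllithium, [Li]C
Why: In this organocerium 1,2-addition, A(1,3) strain with the cis ester of the exocyclic alkene holds the C6 side chain axial, which blocks axial approach to C10, so methyl should enter equatorially from the face anti to that chain and set C10 as (S), while the weakly basic cerium reagent suppresses enolization and spares the hindered enoate at −78 °C.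

**Step 12**
Reactants: 18 hydroxy ester
Product: 19 (2Z)-2-[(2R,3S,4S)-2-[3-(tert-butyldiphenylsilyloxy)propyl]-4-hydroxy-3,4-dimethyl-3-[(3E,7E)-4,8,12-trimethyltrideca-3,7,11-trien-1-yl]cyclohexylidene]propan-1-ol
Conditions: i-Bu2AlH (4 equiv), CH2Cl2, −78 to 0 °C; aq potassium sodium tartrate
Reagents that add atoms: none
Why: Hydride reduction with i-Bu2AlH takes the hindered conjugated ester in the 1,2-sense to the allylic alcohol, with the tertiary alcohol carried as its aluminium alkoxide and the alkene geometry unaffected.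

**Step 13**
Reactants: 19 allylic alcohol
Product: 20 (2Z)-2-[(2R,3S,4S)-2-[3-(tert-butyldiphenylsilyloxy)propyl]-4-hydroxy-3,4-dimethyl-3-[(3E,7E)-4,8,12-trimethyltrideca-3,7,11-trien-1-yl]cyclohexylidene]propanal
Conditions: MnO2 (activated, 20 equiv), CH2Cl2, rt
Reagents that add atoms: none
Why: Allylic oxidation with MnO2 should convert only the allylic primary alcohol into the tetrasubstituted (Z)-enal, without over-oxidation and without touching the tertiary alcohol or the silyl ether.

**Step 14**
Reactants: 20 O-silyl iridal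
Product: 21 iridal, (2Z)-2-[(2R,3S,4S)-4-hydroxy-2-(3-hydroxypropyl)-3,4-dimethyl-3-[(3E,7E)-4,8,12-trimethyltrideca-3,7,11-trien-1-yl]cyclohexylidene]propanal
Conditions: Bu4NF (2 equiv), AcOH (2 equiv), THF, 0 °C to rt
Reagents that add atoms: none
Why: Fluoride desilylation cleaves the primary silyl ether, and the acetic acid buffer should keep the enal from deconjugation or isomerization, which delivers iridal.

**Compound list**

1 | pentane-1,5-diol | OCCCCCO | starting material
2 | 5-(tert-butyldiphenylsilyloxy)pentan-1-ol | OCCCCCO[Si](c1ccccc1)(c1ccccc1)C(C)(C)C | intermediate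
3 | 5-(tert-butyldiphenylsilyloxy)pentanal (not isolated) | O=CCCCCO[Si](c1ccccc1)(c1ccccc1)C(C)(C)C | intermediate
4 | 5-(tert-butyldiphenylsilyloxy)pentanoic acid | OC(=O)CCCCO[Si](c1ccccc1)(c1ccccc1)C(C)(C)C | intermediate
5 | (2E,6E,10E)-geranylgeraniol | CC(C)=CCC/C(C)=C/CC/C(C)=C/CC/C(C)=C/CO | starting material
6 | geranylgeranyl 5-(tert-butyldiphenylsilyloxy)pentanoate | CC(C)=CCC/C(C)=C/CC/C(C)=C/CC/C(C)=C/COC(=O)CCCCO[Si](c1ccccc1)(c1ccccc1)C(C)(C)C | intermediate
7 | Z(O)-boron ketene acetal of 6 carrying the (4S,5S)-diazaborolidin-2-yl group on oxygen (not isolated) | CC(C)=CCC/C(C)=C/CC/C(C)=C/CC/C(C)=C/CO/C(OB1N(S(=O)(=O)c2cc(C(F)(F)F)cc(C(F)(F)F)c2)[C@@H](c2ccccc2)[C@H](c2ccccc2)N1S(=O)(=O)c1cc(C(F)(F)F)cc(C(F)(F)F)c1)=C/CCCO[Si](c1ccccc1)(c1ccccc1)C(C)(C)C | intermediate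
8 | (2S,3R,6E,10E)-2-[3-(tert-butyldiphenylsilyloxy)propyl]-3-ethenyl-3,7,11,15-tetramethylhexadeca-6,10,14-trienoic acid | CC(C)=CCC/C(C)=C/CC/C(C)=C/CC[C@@](C=C)(C)[C@H](CCCO[Si](c1ccccc1)(c1ccccc1)C(C)(C)C)C(=O)O | intermediate
9 | methyl propanoate | CCC(=O)OC | starting material
10 | N-acylimidazole of 8 (not isolated) | CC(C)=CCC/C(C)=C/CC/C(C)=C/CC[C@@](C=C)(C)[C@H](CCCO[Si](c1ccccc1)(c1ccccc1)C(C)(C)C)C(=O)n1ccnc1 | intermediate
11 | methyl (4S,5R,8E,12E)-4-[3-(tert-butyldiphenylsilyloxy)propyl]-5-ethenyl-2,5,9,13,17-pentamethyl-3-oxooctadeca-8,12,16-trienoate (C2 epimers) | CC(C)=CCC/C(C)=C/CC/C(C)=C/CC[C@@](C=C)(C)[C@H](CCCO[Si](c1ccccc1)(c1ccccc1)C(C)(C)C)C(=O)C(C)C(=O)OC | intermediate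
12 | (2E)-enol tosylate of 11 (4S,5R) | CC(C)=CCC/C(C)=C/CC/C(C)=C/CC[C@@](C=C)(C)[C@H](CCCO[Si](c1ccccc1)(c1ccccc1)C(C)(C)C)/C(OS(=O)(=O)c1ccc(C)cc1)=C(/C)C(=O)OC | intermediate
13 | 5-acetyl analogue of 12 (2E,4S,5S) | CC(C)=CCC/C(C)=C/CC/C(C)=C/CC[C@@](C(C)=O)(C)[C@H](CCCO[Si](c1ccccc1)(c1ccccc1)C(C)(C)C)/C(OS(=O)(=O)c1ccc(C)cc1)=C(/C)C(=O)OC | intermediate
14 | 5-[1-(trimethylsilyloxy)ethenyl] analogue (2E,4S,5S) | CC(C)=CCC/C(C)=C/CC/C(C)=C/CC[C@@](C(=C)O[Si](C)(C)C)(C)[C@H](CCCO[Si](c1ccccc1)(c1ccccc1)C(C)(C)C)/C(OS(=O)(=O)c1ccc(C)cc1)=C(/C)C(=O)OC | intermediate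
15 | 5-[1-(trimethylsilyloxy)cyclopropyl] analogue (2E,4S,5S) | CC(C)=CCC/C(C)=C/CC/C(C)=C/CC[C@@](C1(CC1)O[Si](C)(C)C)(C)[C@H](CCCO[Si](c1ccccc1)(c1ccccc1)C(C)(C)C)/C(OS(=O)(=O)c1ccc(C)cc1)=C(/C)C(=O)OC | intermediate
16 | 5-(1-hydroxycyclopropyl) analogue (2E,4S,5S), formed as its cesium alkoxide (not isolated) | CC(C)=CCC/C(C)=C/CC/C(C)=C/CC[C@@](C1(O)CC1)(C)[C@H](CCCO[Si](c1ccccc1)(c1ccccc1)C(C)(C)C)/C(OS(=O)(=O)c1ccc(C)cc1)=C(/C)C(=O)OC | intermediate
17 | methyl (2Z)-2-[(2R,3S)-2-[3-(tert-butyldiphenylsilyloxy)propyl]-3-methyl-4-oxo-3-[(3E,7E)-4,8,12-trimethyltrideca-3,7,11-trien-1-yl]cyclohexylidene]propanoate | CC(C)=CCC/C(C)=C/CC/C(C)=C/CC[C@@]1(C)[C@H](CCCO[Si](c2ccccc2)(c2ccccc2)C(C)(C)C)/C(=C(/C)C(=O)OC)CCC1=O | intermediate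
18 | methyl (2Z)-2-[(2R,3S,4S)-2-[3-(tert-butyldiphenylsilyloxy)propyl]-4-hydroxy-3,4-dimethyl-3-[(3E,7E)-4,8,12-trimethyltrideca-3,7,11-trien-1-yl]cyclohexylidene]propanoate | CC(C)=CCC/C(C)=C/CC/C(C)=C/CC[C@@]1(C)[C@H](CCCO[Si](c2ccccc2)(c2ccccc2)C(C)(C)C)/C(=C(/C)C(=O)OC)CC[C@]1(C)O | intermediate
19 | allylic alcohol corresponding to 18 (CH2OH in place of CO2Me) | CC(C)=CCC/C(C)=C/CC/C(C)=C/CC[C@@]1(C)[C@H](CCCO[Si](c2ccccc2)(c2ccccc2)C(C)(C)C)/C(=C(/C)CO)CC[C@]1(C)O | intermediate
20 | 3-O-(tert-butyldiphenylsilyl)iridal | CC(C)=CCC/C(C)=C/CC/C(C)=C/CC[C@@]1(C)[C@H](CCCO[Si](c2ccccc2)(c2ccccc2)C(C)(C)C)/C(=C(/C)C=O)CC[C@]1(C)O | intermediate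
21 | iridal | CC(C)=CCC/C(C)=C/CC/C(C)=C/CC[C@@]1(C)[C@H](CCCO)/C(=C(/C)C=O)CC[C@]1(C)O | target

**Step count and risks**

Total step count: 14. Longest linear sequence: 14 steps (pentane-1,5-diol to iridal; 12 from geranylgeraniol).

Steps most likely to fail:

Step 10. The process at risk is β-hydride elimination or protonolysis of the palladium homoenolate outrunning the ring-closing reductive elimination, or loss of alkene geometry at the alkenylpalladium stage. The fallback sets out from 13 and comes back at 18. CH2=CHMgBr with CeCl3 (THF, −78 °C) adds to the methyl ketone of 13 to give the tertiary allylic alcohol F1, in which the former ketone methyl is already the C10 methyl; the C10 epimers are separated by chromatography. 9-BBN (THF, rt) hydroborates only the monosubstituted vinyl group to give the B-alkyl-9-borabicyclononane F2. An intramolecular B-alkyl Suzuki–Miyaura coupling with the enol tosylate (Pd(dppf)Cl2, aq K3PO4, THF/DMF, 60 °C) then forms the same C7–C8 bond with retention and gives 18 directly.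

Step 9. The process at risk is loss of chemoselectivity, with the zinc carbenoid also cyclopropanating the three trisubstituted chain alkenes, or opening of the siloxycyclopropane by the ZnI2 formed. The fallback sets out from 14 and comes back at 17 without any carbenoid. A Mannich reaction of 14 with dimethylmethyleneiminium iodide (CH2Cl2, rt) gives the β-dimethylamino ketone F3. Quaternization with MeI and elimination with NaHCO3 gives the vinyl ketone F4. Copper-catalysed conjugate borylation (B2pin2, CuCl, NaOt-Bu, MeOH, THF) gives the β-pinacolboryl ketone F5. An intramolecular alkyl Suzuki–Miyaura coupling with the enol tosylate (Pd(OAc)2, RuPhos, K2CO3, toluene/H2O, 80 °C) closes C7–C8 and gives 17.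

Step 11. The process at risk is poor facial selectivity in the kinetically controlled addition to the hindered ketone, or enolization. The fallback sets out from 17 and comes back at 19 under thermodynamic control. Corey–Chaykovsky epoxidation with dimethylsulfoxonium methylide (Me3S(O)I, NaH, DMSO/THF, rt to 50 °C), whose reversible betaine formation should place the new C–C bond equatorial, gives the spiro-epoxide F6. LiAlH4 (THF, 0 °C) opens it at the CH2 terminus to the C10 methyl carbinol and reduces the ester in the same operation, giving 19.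

**Further compounds**

F1 | step 10 | methyl (2E,4S,5S,8E,12E)-4-[3-(tert-butyldiphenylsilyloxy)propyl]-5-[(2S)-2-hydroxybut-3-en-2-yl]-2,5,9,13,17-pentamethyl-3-(tosyloxy)octadeca-2,8,12,16-tetraenoate | CC(C)=CCC/C(C)=C/CC/C(C)=C/CC[C@@]([C@@](C)(O)C=C)(C)[C@H](CCCO[Si](c1ccccc1)(c1ccccc1)C(C)(C)C)/C(OS(=O)(=O)c1ccc(C)cc1)=C(/C)C(=O)OC
F2 | step 10 | 5-[(2S)-4-(9-borabicyclo[3.3.1]nonan-9-yl)-2-hydroxybutan-2-yl] analogue of F1 | CC(C)=CCC/C(C)=C/CC/C(C)=C/CC[C@@]([C@@](C)(O)CCB1C2CCCC1CCC2)(C)[C@H](CCCO[Si](c1ccccc1)(c1ccccc1)C(C)(C)C)/C(OS(=O)(=O)c1ccc(C)cc1)=C(/C)C(=O)OC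
F3 | step 9 | 5-[3-(dimethylamino)propanoyl] analogue of 13 (2E,4S,5S) | CC(C)=CCC/C(C)=C/CC/C(C)=C/CC[C@@](C(=O)CCN(C)C)(C)[C@H](CCCO[Si](c1ccccc1)(c1ccccc1)C(C)(C)C)/C(OS(=O)(=O)c1ccc(C)cc1)=C(/C)C(=O)OC
F4 | step 9 | 5-(prop-2-enoyl) analogue of 13 (2E,4S,5S) | CC(C)=CCC/C(C)=C/CC/C(C)=C/CC[C@@](C(=O)C=C)(C)[C@H](CCCO[Si](c1ccccc1)(c1ccccc1)C(C)(C)C)/C(OS(=O)(=O)c1ccc(C)cc1)=C(/C)C(=O)OC
F5 | step 9 | 5-[3-(4,4,5,5-tetramethyl-1,3,2-dioxaborolan-2-yl)propanoyl] analogue of 13 (2E,4S,5S) | CC(C)=CCC/C(C)=C/CC/C(C)=C/CC[C@@](C(=O)CCB1OC(C)(C)C(C)(C)O1)(C)[C@H](CCCO[Si](c1ccccc1)(c1ccccc1)C(C)(C)C)/C(OS(=O)(=O)c1ccc(C)cc1)=C(/C)C(=O)OC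
F6 | step 11 | spiro-epoxide of 17 (oxirane on the former carbonyl carbon, oxygen cis to the C11 methyl) | CC(C)=CCC/C(C)=C/CC/C(C)=C/CC[C@@]1(C)[C@H](CCCO[Si](c3ccccc3)(c3ccccc3)C(C)(C)C)/C(=C(/C)C(=O)OC)CC[C@@]12CO2
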